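**Retrosynthetic overview**
- The phenol OH comes from a formyl group. The last step is a Baeyer–Villiger oxidation and formate cleavage of a 2-aryloxybenzaldehyde, so CHO serves as both masked OH and SNAr activator.
- The diaryl ether C–O bond comes from SNAr of 2,4-dibromophenol on 3,5-dibromo-2-fluoro-4-methoxybenzaldehyde, where F is ortho to CHO.
- That fluoroaldehyde comes from O-methylation, preceded by OH-directed double bromination of 2-fluoro-4-hydroxybenzaldehyde. The bromines go in early because C3 is hard to brominate once it lies between two ether oxygens.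
- No ring is formed. Ring A (the phenol ring) and ring B (the dibromophenoxy ring) are bought as benzenes and joined in step 3.

Assumption: the SMILES holds no stereocentre and the diaryl ether axis rotates freely, so the target is achiral and no step needs stereocontrol.

**Route**

Step 1
Reactants: 1 2-fluoro-4-hydroxybenzaldehyde
Product: 3 3,5-dibromo-2-fluoro-4-hydroxybenzaldehyde, via 5-bromo-2-fluoro-4-hydroxybenzaldehyde 2 (not isolated)
Conditions: Br2 (2.1 equiv), AcOH, rt, 3 h
Reagents that add atoms: bromine, BrBr
Why: Electrophilic aromatic bromination: the free 4-OH activates both of its ortho positions C5 and C3, which are also meta to CHO, whereas C6 is meta to OH and ortho to CHO, so exactly two bromines enter and no stereocentre is created.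

Step 2
Reactants: 3 3,5-dibromo-2-fluoro-4-hydroxybenzaldehyde
Product: 4 3,5-dibromo-2-fluoro-4-methoxybenzaldehyde
Conditions: MeI (1.3 equiv), K2CO3 (1.5 equiv), DMF, rt, 12 h
Reagents that add atoms: iodomethane (MeI), CI
Why: Williamson-type SN2 O-methylation of the acidic 2,6-dibromophenoxide, which is too weak a nucleophile to displace the aryl fluoride of a second molecule at room temperature.

Step 3
Reactants: 4 3,5-dibromo-2-fluoro-4-methoxybenzaldehyde, 5 2,4-dibromophenol (1.1 equiv)
Product: 6 3,5-dibromo-2-(2,4-dibromophenoxy)-4-methoxybenzaldehyde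
Conditions: K2CO3 (1.5 equiv), DMF, 80 °C, 8 h
Reagents that add atoms: none
Why: Nucleophilic aromatic substitution (SNAr, addition–elimination through a Meisenheimer adduct): fluoride sits ortho to the formyl group and is further activated inductively by the two bromines, while all four C–Br bonds are meta to CHO or on an unactivated ring and stay untouched.

Step 4
Reactants: 6 3,5-dibromo-2-(2,4-dibromophenoxy)-4-methoxybenzaldehyde
Product: 8 3,5-dibromo-2-(2,4-dibromophenoxy)-4-methoxyphenol, via aryl formate 7 (not isolated)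
Conditions: mCPBA (1.5 equiv), CH2Cl2, 40 °C, 16 h; then MeOH, cat. conc. HCl, rt, 1 h
Reagents that add atoms: 3-chloroperoxybenzoic acid (mCPBA), O=C(OO)c1cccc(Cl)c1
Why: Baeyer–Villiger oxidation in which the aryl group, enriched by the ortho aryloxy and para methoxy oxygens, migrates in the Criegee adduct to give the aryl formate, which acid-catalysed transesterification with methanol cleaves to the free phenol without touching the methyl ether, the diaryl ether or the C–Br bonds.

**Compound list**
1 | 2-fluoro-4-hydroxybenzaldehyde | O=Cc1ccc(O)cc1F | starting material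
2 | 5-bromo-2-fluoro-4-hydroxybenzaldehyde | O=Cc1cc(Br)c(O)cc1F | intermediate
3 | 3,5-dibromo-2-fluoro-4-hydroxybenzaldehyde | O=Cc1cc(Br)c(O)c(Br)c1F | intermediate
4 | 3,5-dibromo-2-fluoro-4-methoxybenzaldehyde | O=Cc1cc(Br)c(OC)c(Br)c1F | intermediate
5 | 2,4-dibromophenol | Oc1ccc(Br)cc1Br | starting material
6 | 3,5-dibromo-2-(2,4-dibromophenoxy)-4-methoxybenzaldehyde | O=Cc1cc(Br)c(OC)c(Br)c1Oc2ccc(Br)cc2Br | intermediate
7 | 3,5-dibromo-2-(2,4-dibromophenoxy)-4-methoxyphenyl formate | O=COc1cc(Br)c(OC)c(Br)c1Oc2ccc(Br)cc2Br | intermediate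
8 | 3,5-dibromo-2-(2,4-dibromophenoxy)-4-methoxyphenol (achiral) | COc1c(Br)cc(O)c(Oc2ccc(Br)cc2Br)c1Br | target

Total step count: 4
Longest linear sequence: 4 (1 → 3 → 4 → 6 → 8)

**Steps most likely to fail**

Most at risk is step 4. Ring A carries two bromines, and its 4-methoxy group is twisted out of conjugation by them. Hydride migration to the benzoic acid, or simply slow conversion, may therefore compete with aryl migration.

The fallback sets out from 6 and comes back at 8. It swaps the formyl group for an acetyl group.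
- MeMgBr (THF, −78 °C) adds to the aldehyde to give racemic 1-[3,5-dibromo-2-(2,4-dibromophenoxy)-4-methoxyphenyl]ethanol F1.
- Dess–Martin periodinane (CH2Cl2, rt) oxidises it to 1-[3,5-dibromo-2-(2,4-dibromophenoxy)-4-methoxyphenyl]ethanone F2.
- Baeyer–Villiger oxidation with CF3CO3H (urea–H2O2, (CF3CO)2O, Na2HPO4, CH2Cl2, 0 °C to rt) gives 3,5-dibromo-2-(2,4-dibromophenoxy)-4-methoxyphenyl acetate F3. Only the aryl group can move here, because methyl migrates far worse.
- Methanolysis (cat. K2CO3, MeOH, rt) then gives 8.

Second is step 3. C2 is flanked by CHO and Br, and the nucleophile is a weak, ortho-substituted phenoxide. At the temperature needed it may instead attack the O–CH3 group, because 2,6-dibromo-4-formylphenoxide is a good leaving group.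

The fallback sets out from 4 and comes back at 6. It reverses the polarity of the ether bond formation.
- The small nucleophile hydroxide (KOH, DMSO/H2O, 40 °C, then acid) replaces fluoride to give 3,5-dibromo-2-hydroxy-4-methoxybenzaldehyde F4.
- Ring B is delivered as an electrophile, (2,4-dibromophenyl)(2,4,6-trimethoxyphenyl)iodonium tosylate F5. It is made in one pot from 2,4-dibromo-1-iodobenzene (mCPBA, TsOH·H2O, MeCN, 77 °C, then 1,3,5-trimethoxybenzene).
- F4 is O-arylated by F5 (K2CO3, MeCN, 60 °C) to give 6. Metal-free ligand coupling at trivalent iodine transfers the electron-poorer, ortho-substituted aryl group, tolerates crowded phenoxides, and leaves the trimethoxyphenyl group on iodine.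

Third is step 1. The second bromination at C3, between F and OH, may lag. Forcing it with excess Br2 invites ipso attack para to the OH, with loss of the formyl group.

The fallback sets out from 2, isolated this time by stopping at 1.0 equiv of Br2, and comes back at 4. It sets the C3–Br bond by directed ortho-metalation instead of electrophilic substitution.
- Methylation (MeI, K2CO3, DMF, rt) gives 5-bromo-2-fluoro-4-methoxybenzaldehyde F6.
- Acetalisation (ethylene glycol, cat. TsOH, toluene, Dean–Stark) gives 2-(5-bromo-2-fluoro-4-methoxyphenyl)-1,3-dioxolane F7.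
- LiN(i-Pr)2 (THF, −78 °C) removes the most acidic proton, the one between F and OMe, to give [3-bromo-5-(1,3-dioxolan-2-yl)-6-fluoro-2-methoxyphenyl]lithium F8.
- Quenching with BrCCl2CCl2Br gives 2-(3,5-dibromo-2-fluoro-4-methoxyphenyl)-1,3-dioxolane F9.
- Aqueous HCl in THF at rt unmasks the aldehyde to give 4.

**Further compounds**
F1 | step 4 | racemic 1-[3,5-dibromo-2-(2,4-dibromophenoxy)-4-methoxyphenyl]ethanol | CC(O)c1cc(Br)c(OC)c(Br)c1Oc2ccc(Br)cc2Br
F2 | step 4 | 1-[3,5-dibromo-2-(2,4-dibromophenoxy)-4-methoxyphenyl]ethanone | CC(=O)c1cc(Br)c(OC)c(Br)c1Oc2ccc(Br)cc2Br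
F3 | step 4 | 3,5-dibromo-2-(2,4-dibromophenoxy)-4-methoxyphenyl acetate | CC(=O)Oc1cc(Br)c(OC)c(Br)c1Oc2ccc(Br)cc2Br
F4 | step 3 | 3,5-dibromo-2-hydroxy-4-methoxybenzaldehyde | O=Cc1cc(Br)c(OC)c(Br)c1O
F5 | step 3 | (2,4-dibromophenyl)(2,4,6-trimethoxyphenyl)iodonium tosylate | COc1cc(OC)c([I+]c2ccc(Br)cc2Br)c(OC)c1.Cc1ccc(cc1)S(=O)(=O)[O-]
F6 | step 1 | 5-bromo-2-fluoro-4-methoxybenzaldehyde | O=Cc1cc(Br)c(OC)cc1F
F7 | step 1 | 2-(5-bromo-2-fluoro-4-methoxyphenyl)-1,3-dioxolane | COc1cc(F)c(C2OCCO2)cc1Br
F8 | step 1 | [3-bromo-5-(1,3-dioxolan-2-yl)-6-fluoro-2-methoxyphenyl]lithium | [Li]c1c(F)c(C2OCCO2)cc(Br)c1OC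
F9 | step 1 | 2-(3,5-dibromo-2-fluoro-4-methoxyphenyl)-1,3-dioxolane | COc1c(Br)cc(C2OCCO2)c(F)c1Br
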